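## Structural features

The target is a 3',3'''-linked biflavonoid. An (S)-5,7,4'-trihydroxyflavanone (rings A, C, B) and a 5,7,4'-trihydroxyflavone (rings A', C', B') are joined by one biaryl bond between C3' of ring B and C3''' of ring B'. Each of these carbons is ortho to a 4'-hydroxyl, so rings B and B' together form a 2,2'-biphenol. The only stereocentre is C2 of the flavanone, a benzylic ether carbon with no stereogenic neighbour; the biaryl axis has just two ortho substituents and is not configurationally stable. C2 is the fragile point: base, heat or strong acid can open ring C by retro-oxa-Michael reaction to the 2'-hydroxychalcone, helped by the para oxygen of ring B, and reclosure gives racemate. The six phenols, the C2''=C3'' bond of the flavone and the benzylic O1–C2 bond further restrict late oxidants and reductants. The real difficulty is twofold: setting and keeping one labile benzylic ether centre, and telling apart two halves that differ only by two hydrogens at C2''/C3''. The key step exploits this near-identity. With ring C' at the flavanone oxidation level the molecule is a C2-symmetric (2S,2''S)-bis-flavanone on a symmetric biphenol, so both O1–C2 bonds can be formed in one operation. Because the two rings C are then homotopic, removing H2 from either gives the same compound.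

## Logic of the disconnections

14 to 13. The six phenolic O–H bonds of 14 are replaced by O–CH2Ph bonds. The phenols have to be masked through base, Lewis acid and oxidant, and one protecting group type allows one neutral, reductive final operation. The skeleton is not simplified. The forward demand is a hydrogenolysis that stops before the C2''=C3'' bond or the O1–C2 bond reacts.

13 to 11, through 12. No skeletal bond is cut; the C2''–H and C3''–H bonds are restored. This uncovers the C2 symmetry: both halves become identical and the number of different building blocks falls from four to two. The forward demand is oxidation of exactly one of two equivalent rings C, under conditions that leave C2 of the other ring alone. That step is statistical by nature and depends on recycling recovered 11.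

11 to 9, through 10. A tert-butoxycarbonyl group is put back on C3 and on C3'' (the C3–CO2 bonds). The ester is the activating and catalyst-binding group of the ring closure and has no place in the target. The gain is a doubly activated acceptor in the next retro-step. The forward demand is ester cleavage and decarboxylation without opening ring C.

9 to 8. The O1–C2 and O1''–C2'' bonds are cut. This removes both heterocycles and all four stereocentres at once and leaves an achiral, symmetric bis-enone with two free phenols. The forward demand is two catalyst-controlled conjugate additions of the same facial sense, with no help from the substrate.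

8 to 4 and two molecules of 7. The two alkylidene C=C bonds (the future C2–C3 and C2''–C3'' bonds) are cut. A CH-acidic β-keto ester and an aromatic aldehyde are the natural partners, and the symmetric core allows growth in two directions from one dialdehyde. The forward demand is a double condensation that does not trigger the ring closure early; the alkene geometry need not be controlled.

7 to 6 to 5. First the C–C bond between the acetyl carbon and the ester carbonyl is cut, then two O–CH2Ph bonds. This leads back to a commercial phloroglucinol ketone. The forward demands are acylation on carbon in the presence of an ortho phenoxide, and benzylation of two hydroxyls while the hydrogen-bonded one stays free.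

4 to 2, through 3, to 1. The biaryl bond C3'–C3''' is cut, then one O–CH2Ph bond. Because the biaryl is symmetric, a single aryl bromide serves as both coupling partners. The forward demand is that half of the bromide is converted into the boron partner and coupled with the other half in the same flask, ortho to an ether and with free aldehydes present.

## Other disconnections considered

Alternative 1: The cut is the C4a–C5 bond of ring A' in the flavone half. The phloroglucinol ring would be made last, from a pyran-4-one that already carries ring B' and the biaryl bond.
- Forward key step: Mg(OMe)2 would chelate the β-keto ester side chain of pyranone A1. Deprotonation of the methylene next to the ring gives an extended enolate, and the ring carbon that becomes C4a attacks the ester carbonyl in a 6-exo-trig Claisen condensation. Loss of methoxide and tautomerisation would give the 5,7-dihydroxyflavone A2.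
- In favour: ring A' arrives with both hydroxyls free and placed by the chain itself. The flavone half is formed at its final oxidation level, so no statistical oxidation is needed; on this point the alternative is better than the chosen plan.
- Against: A1 is a masked polyketide on an unsymmetrical biaryl and needs a cross-coupling and several chain-building steps. Such poly-β-carbonyl chains can also close by aldol addition onto the side-chain ketone, or the pyranone can be opened by methoxide. Above all, A2 has neither the stereocentre nor any atom of rings A and C of the flavanone half. Its chloride sits para to an ether oxygen and is a sluggish handle. It would still have to be turned into a formyl or vinyl group and then into an (S)-flavanone, next to a free dihydroxyflavone that would need reprotection.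
- Comparison: in structure it ignores the hidden symmetry and builds the halves one after the other. In mechanism its key step is enolate chemistry without a stereochemical question, so it is the equal of the chosen plan in predictability of the ring closure itself, but it only postpones the asymmetric problem. In step economy it would be clearly longer.

Alternative 2: The cut is the C3''–C4'' bond of the flavone half, with the 1,3-dioxygenated unit C2''–C3''–C4'' carried as a 3,5-diaryl isoxazole.
- Forward key step: 1,3-dipolar cycloaddition of the stable nitrile oxide A4 to the ethynyl group on ring B' of the preformed (S)-flavanone alkyne A3 would give isoxazole A5. The nitrile oxide carbon bonds to the terminal alkyne carbon (the future C3''–C4'' bond) and its oxygen to the internal carbon (a temporary O–C2'' bond).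
- In favour: the cycloaddition is concerted, neutral and runs near room temperature. The regiochemistry with a terminal aryl alkyne is dependable, and a nitrile oxide flanked by two ortho ether groups does not dimerise. In mildness and in convergence this key step is better than the chosen one, it does not disturb the flavanone stereocentre, and no statistical oxidation is needed.
- Against: A5 is still several operations from a flavone. These are reductive N–O cleavage, hydrolysis of the resulting enamine function, liberation of exactly one ortho phenol out of three benzyl ethers, and acid cyclodehydration. The reduction competes with the C4 ketone, the benzylic O1–C2 bond and the benzyl ethers, and the acid step is the kind of condition that can open ring C. A3 itself needs an enantioselective flavanone synthesis on one arm, on a biaryl whose two rings B must first be differentiated. The alkyne must also be introduced without a base strong enough to racemise C2.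
- Comparison: in structure it cannot use the symmetry. In mechanism the cycloaddition is more certain than a double organocatalytic closure, but enantiopurity would rest on a single catalytic event with no diastereomer to filter off. In step economy it would be longer despite its convergence.

Alternative 3: The cut is the C4–C4a bond of the flavanone ring C. The O1–C2 ether bond and the stereocentre are made earlier by Mitsunobu inversion.
- Forward key step: trifluoroacetic anhydride would convert acid A6 into a mixed anhydride. The carbon ortho to the ether oxygen of the 3,5-bis(benzyloxy)phenoxy ring attacks it in a 6-exo-trig Friedel–Crafts acylation and gives A7.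
- In favour: the configuration comes from a stereospecific substitution of an alcohol of known configuration, so the absolute sense is predictable without reliance on catalyst facial selectivity in the ring closure; in that certainty the alternative is better than the chosen plan. The two ortho positions of the phenoxy ring are equivalent and the ring is electron-rich enough to need no Lewis acid. The flavone half is already in place, so no statistical step is needed, which is also better.
- Against: the carbinol carbon is benzylic and para to an oxygen, so the Mitsunobu step can leak through an ion pair or eliminate to a cinnamate. The 4'-acetate of A6 and A7 is there to damp this and costs a third kind of protecting group and unsymmetrical protection of the biphenol. Once the carboxyl is activated, the β-aryloxy acid can lose the phenoxide by β-elimination, which would give achiral material and racemic product on re-addition. The acidic medium also threatens the benzyl ethers on the very electron-rich rings. The enantioenriched alcohol needs its own asymmetric step.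
- Comparison: in structure it is linear and builds the flavanone on a finished flavone–biaryl. In mechanism a stereospecific step replaces a stereoselective one, in principle an equal, but the centre that matters is more exposed to ionisation. In step economy it would need more operations, among them the Mitsunobu step, ester hydrolysis, cyclisation and a separate acetate removal.

Key step: step 6

Assumption: of the two pseudo-enantiomeric cinchona thioureas, the quinidine-derived one is taken to give the 2S sense with this substrate class; if a one-arm model shows the opposite sense, the quinine-derived catalyst replaces it with nothing else changed.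

## Route

Step 1
Reactants: 1 3-bromo-4-hydroxybenzaldehyde
Product: 2 4-(benzyloxy)-3-bromobenzaldehyde
Conditions: BnBr (1.1 equiv), K2CO3 (1.5 equiv), DMF, rt
Reagents that add atoms: benzyl bromide, BrCc1ccccc1
Why: Williamson ether synthesis; the phenol is acidified by the para formyl and ortho bromo groups and its phenoxide is alkylated by the SN2-reactive benzylic bromide.

Step 2
Reactants: 2 4-(benzyloxy)-3-bromobenzaldehyde (two molecules per molecule of product, added in two halves)
Product: 4 6,6'-bis(benzyloxy)biphenyl-3,3'-dicarbaldehyde, via aryl pinacol boronate 3 (not isolated)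
Conditions: (a) first half of 2, B2pin2 (1.1 equiv on this half), Pd(dppf)Cl2 (3 mol%), KOAc (3 equiv), dioxane, 90 °C; (b) second half of 2, 2 M aq K2CO3, 90 °C
Reagents that add atoms: none
Why: Miyaura borylation followed in the same flask by Suzuki–Miyaura coupling on the same zerovalent palladium catalyst; KOAc is too weak a base to start the coupling during borylation, and the stronger aqueous carbonate then activates boronate 3 for transmetallation. Aldehydes and benzyl ethers are inert, and a biaryl with only two ortho ether groups forms without steric difficulty.

Step 3
Reactants: 5 2',4',6'-trihydroxyacetophenone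
Product: 6 1-[2,4-bis(benzyloxy)-6-hydroxyphenyl]ethanone
Conditions: BnBr (2.1 equiv), K2CO3 (2.2 equiv), DMF, 0 °C to rt
Reagents that add atoms: benzyl bromide, BrCc1ccccc1
Why: Williamson ether synthesis; the para hydroxyl and one ortho hydroxyl are alkylated, while the last ortho hydroxyl is held in a six-membered hydrogen bond to the acetyl oxygen and is the least acidic and least nucleophilic. With a limiting amount of BnBr the reaction should stop at the dibenzyl ether.

Step 4
Reactants: 6 1-[2,4-bis(benzyloxy)-6-hydroxyphenyl]ethanone
Product: 7 tert-butyl 3-[2,4-bis(benzyloxy)-6-hydroxyphenyl]-3-oxopropanoate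
Conditions: LiN(SiMe3)2 (3.3 equiv), THF, −78 °C; Boc2O (1.1 equiv), −78 to −20 °C; cold aq NH4Cl
Reagents that add atoms: di-tert-butyl dicarbonate, CC(C)(C)OC(=O)OC(=O)OC(C)(C)C
Why: Claisen-type C-acylation of the ketone enolate within the phenoxide–enolate dianion; the third equivalent of base deprotonates the β-keto ester as it forms and draws the equilibrium to the C-acylated product. Any carbonate formed on the phenoxide oxygen is relayed to carbon by a 1,5-acyl shift of the Baker–Venkataraman type. The cold quench is meant to prevent lactonisation of the product onto its own phenol.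

Step 5
Reactants: 4 6,6'-bis(benzyloxy)biphenyl-3,3'-dicarbaldehyde; 7 tert-butyl 3-[2,4-bis(benzyloxy)-6-hydroxyphenyl]-3-oxopropanoate (2.2 equiv)
Product: 8 di-tert-butyl 3,3'-[6,6'-bis(benzyloxy)biphenyl-3,3'-diyl]bis{2-[2,4-bis(benzyloxy)-6-hydroxybenzoyl]prop-2-enoate}, mixture of alkene isomers
Conditions: piperidine (0.2 equiv), AcOH (0.2 equiv), 4 Å molecular sieves, toluene, rt; quick filtration through silica, used at once
Reagents that add atoms: none
Why: Twofold Knoevenagel condensation by iminium activation of the aldehydes with piperidinium acetate, driven by water removal on the sieves. The alkene geometry is left uncontrolled because both isomers feed the same cyclisation, and room temperature, the buffered amine and the chelated phenol should keep uncatalysed ring closure low.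

Step 6
Reactants: 8 di-tert-butyl 3,3'-[6,6'-bis(benzyloxy)biphenyl-3,3'-diyl]bis{2-[2,4-bis(benzyloxy)-6-hydroxybenzoyl]prop-2-enoate}
Product: 11 (2S,2''S)-2,2''-[6,6'-bis(benzyloxy)biphenyl-3,3'-diyl]bis[5,7-bis(benzyloxy)-2,3-dihydro-4H-chromen-4-one], via bis-flavanone di-tert-butyl ester 9 (not isolated), via bis(β-keto acid) 10 (not isolated)
Conditions: thiourea from 9-amino-9-deoxy-epi-quinidine and 3,5-bis(trifluoromethyl)phenyl isothiocyanate (20 mol%), toluene, −25 °C; then TsOH·H2O (4 equiv), 80 °C
Reagents that add atoms: none
Why: The quinuclidine nitrogen of the catalyst removes the chelated phenol proton while the two thiourea N–H bonds hold the β-keto ester oxygens, so each ion-paired phenoxide adds to the β-carbon of its own alkylidene on one face and the ester enolate is then protonated (bifunctional base and hydrogen-bond catalysis of an oxa-Michael addition). The closest known reaction type is the cinchona-thiourea-catalysed enantioselective cyclisation of one-armed alkylidene β-keto esters to 3-carboxyflavanones with acid decarboxylation in the same flask; it is used here twice within one molecule. Ring C and ring C' are each closed in the 6-endo-trig mode by formation of the O1–C2 and O1''–C2'' bonds. Both C2 centres are set by the catalyst alone, because the arms are identical, far apart and free of any other stereogenic element, whereas the C3 centres of 9 are under thermodynamic control through the enolisable β-keto ester and settle trans to the aryl group, (2S,3R) in each arm. The selectivity needed is facial and is needed twice; the substrate secures it through the tert-butyl ester, which supplies the second binding point and raises the electrophilicity of the β-carbon so that closure runs at −25 °C where the uncatalysed background is slow, and the alkene isomers are expected to converge because they equilibrate by reversible amine addition and share the bound dicarbonyl geometry. TsOH then cleaves both tert-butyl esters with loss of 2-methylpropene, and the β-keto acids of 10 lose CO2 through the cyclic six-membered transition state, which removes C3 as a stereocentre and leaves C2 untouched. Since the two closures are independent, most minor-sense events end in the meso (2R,2''S) diastereomer, and its removal by crystallisation or chromatography should leave 11 in higher enantiopurity than a single closure provides.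

Step 7
Reactants: 11 (2S,2''S)-2,2''-[6,6'-bis(benzyloxy)biphenyl-3,3'-diyl]bis[5,7-bis(benzyloxy)-2,3-dihydro-4H-chromen-4-one]
Product: 13 (2S)-5,7-bis(benzyloxy)-2-{6,6'-bis(benzyloxy)-3'-[5,7-bis(benzyloxy)-4-oxo-4H-chromen-2-yl]biphenyl-3-yl}-2,3-dihydro-4H-chromen-4-one, via mono(trimethylsilyl enol ether) 12 (not isolated)
Conditions: (a) TMSOTf (1.0 equiv), Et3N (1.5 equiv), CH2Cl2, −20 to 0 °C; cold aq NaHCO3 wash, solvent exchange; (b) Pd(OAc)2 (1.1 equiv), MeCN, rt; recovered 11 recycled
Reagents that add atoms: none
Why: Soft enolisation of one of the two equivalent ketones, then Saegusa–Ito oxidation: divalent palladium forms the C3 palladium enolate and syn β-hydride elimination of the C2–H bond gives the flavone. Both stages run at or below room temperature, so the other ring C is never exposed to the hot acidic medium of an iodine–DMSO dehydrogenation, which could open it reversibly. The limiting amount of silylating agent caps the mono-oxidised product near one half of the material per pass, and untouched 11 returns with its stereocentres intact.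

Step 8
Reactants: 13 (2S)-5,7-bis(benzyloxy)-2-{6,6'-bis(benzyloxy)-3'-[5,7-bis(benzyloxy)-4-oxo-4H-chromen-2-yl]biphenyl-3-yl}-2,3-dihydro-4H-chromen-4-one
Product: 14 (2S)-5,7-dihydroxy-2-{6,6'-dihydroxy-3'-[5,7-dihydroxy-4-oxo-4H-chromen-2-yl]biphenyl-3-yl}-2,3-dihydro-4H-chromen-4-one (CNP0184920.1)
Conditions: H2 (1 atm), 10% Pd/C, THF/MeOH, rt, stopped at full debenzylation
Reagents that add atoms: none
Why: Catalytic hydrogenolysis of six aryl benzyl ethers under neutral conditions at room temperature, which should not touch the C2 configuration. The conjugated C2''=C3'' bond, the C4 ketone and the cyclic benzylic O1–C2 bond are reduced much more slowly than O-benzyl groups, so stopping at the end of hydrogen uptake should give the hexaphenol.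

## Compound list

1 | 3-bromo-4-hydroxybenzaldehyde | O=Cc1ccc(O)c(Br)c1 | starting material
2 | 4-(benzyloxy)-3-bromobenzaldehyde | O=Cc1ccc(OCc2ccccc2)c(Br)c1 | intermediate
3 | 4-(benzyloxy)-3-(4,4,5,5-tetramethyl-1,3,2-dioxaborolan-2-yl)benzaldehyde | O=Cc1ccc(OCc2ccccc2)c(B2OC(C)(C)C(C)(C)O2)c1 | intermediate (not isolated)
4 | 6,6'-bis(benzyloxy)biphenyl-3,3'-dicarbaldehyde | O=Cc1ccc(OCc2ccccc2)c(-c2cc(C=O)ccc2OCc2ccccc2)c1 | intermediate
5 | 2',4',6'-trihydroxyacetophenone | CC(=O)c1c(O)cc(O)cc1O | starting material
6 | 1-[2,4-bis(benzyloxy)-6-hydroxyphenyl]ethanone | CC(=O)c1c(O)cc(OCc2ccccc2)cc1OCc1ccccc1 | intermediate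
7 | tert-butyl 3-[2,4-bis(benzyloxy)-6-hydroxyphenyl]-3-oxopropanoate | CC(C)(C)OC(=O)CC(=O)c1c(O)cc(OCc2ccccc2)cc1OCc1ccccc1 | intermediate
8 | di-tert-butyl 3,3'-[6,6'-bis(benzyloxy)biphenyl-3,3'-diyl]bis{2-[2,4-bis(benzyloxy)-6-hydroxybenzoyl]prop-2-enoate}, mixture of alkene isomers | CC(C)(C)OC(=O)C(=Cc1ccc(OCc2ccccc2)c(-c2cc(C=C(C(=O)OC(C)(C)C)C(=O)c3c(O)cc(OCc4ccccc4)cc3OCc3ccccc3)ccc2OCc2ccccc2)c1)C(=O)c1c(O)cc(OCc2ccccc2)cc1OCc1ccccc1 | intermediate
9 | di-tert-butyl (2S,3R,2''S,3''R)-2,2''-[6,6'-bis(benzyloxy)biphenyl-3,3'-diyl]bis[5,7-bis(benzyloxy)-4-oxo-2,3-dihydro-4H-chromene-3-carboxylate], ester trans to aryl in each ring | O=C1[C@H](C(=O)OC(C)(C)C)[C@@H](c2ccc(OCc3ccccc3)c(-c3cc([C@H]4Oc5cc(OCc6ccccc6)cc(OCc6ccccc6)c5C(=O)[C@@H]4C(=O)OC(C)(C)C)ccc3OCc3ccccc3)c2)Oc2cc(OCc3ccccc3)cc(OCc3ccccc3)c21 | intermediate (not isolated)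
10 | (2S,3R,2''S,3''R)-2,2''-[6,6'-bis(benzyloxy)biphenyl-3,3'-diyl]bis[5,7-bis(benzyloxy)-4-oxo-2,3-dihydro-4H-chromene-3-carboxylic acid] | O=C1[C@H](C(=O)O)[C@@H](c2ccc(OCc3ccccc3)c(-c3cc([C@H]4Oc5cc(OCc6ccccc6)cc(OCc6ccccc6)c5C(=O)[C@@H]4C(=O)O)ccc3OCc3ccccc3)c2)Oc2cc(OCc3ccccc3)cc(OCc3ccccc3)c21 | intermediate (not isolated)
11 | (2S,2''S)-2,2''-[6,6'-bis(benzyloxy)biphenyl-3,3'-diyl]bis[5,7-bis(benzyloxy)-2,3-dihydro-4H-chromen-4-one] | O=C1C[C@@H](c2ccc(OCc3ccccc3)c(-c3cc([C@H]4Oc5cc(OCc6ccccc6)cc(OCc6ccccc6)c5C(=O)C4)ccc3OCc3ccccc3)c2)Oc2cc(OCc3ccccc3)cc(OCc3ccccc3)c21 | intermediate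
12 | mono(trimethylsilyl enol ether) of 11: one (2S)-flavanone unit and one (2S)-5,7-bis(benzyloxy)-4-(trimethylsilyloxy)-2H-chromen-2-yl unit on the same biaryl | C[Si](C)(C)OC1=C[C@@H](c2ccc(OCc3ccccc3)c(-c3cc([C@H]4Oc5cc(OCc6ccccc6)cc(OCc6ccccc6)c5C(=O)C4)ccc3OCc3ccccc3)c2)Oc2cc(OCc3ccccc3)cc(OCc3ccccc3)c21 | intermediate (not isolated)
13 | (2S)-5,7-bis(benzyloxy)-2-{6,6'-bis(benzyloxy)-3'-[5,7-bis(benzyloxy)-4-oxo-4H-chromen-2-yl]biphenyl-3-yl}-2,3-dihydro-4H-chromen-4-one | O=C1C[C@@H](c2ccc(OCc3ccccc3)c(-c3cc(-c4cc(=O)c5c(OCc6ccccc6)cc(OCc6ccccc6)cc5o4)ccc3OCc3ccccc3)c2)Oc2cc(OCc3ccccc3)cc(OCc3ccccc3)c21 | intermediate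
14 | (2S)-5,7-dihydroxy-2-{6,6'-dihydroxy-3'-[5,7-dihydroxy-4-oxo-4H-chromen-2-yl]biphenyl-3-yl}-2,3-dihydro-4H-chromen-4-one | O=C1C[C@@H](c2ccc(O)c(-c3cc(-c4cc(=O)c5c(O)cc(O)cc5o4)ccc3O)c2)Oc2cc(O)cc(O)c21 | target

## Step count and least certain steps

Total step count: 8. Longest linear sequence: 6 steps (steps 3, 4, 5, 6, 7 and 8 from 5; the sequence from 1 through steps 1, 2, 5, 6, 7 and 8 is equally long).

Step 6 (key step).
- What may go wrong: facial control may be lost in one of the two closures, or the second closure may lag. The acyl group is a 2,6-dioxygenated, electron-rich benzoyl group twisted out of the enone plane, a less tested member of the substrate class. Each minor-sense event gives the meso diastereomer, and because the two stereocentres are separated by the whole biaryl its removal may be inefficient. Enantiopurity would then fall back to that of a single closure. Partial reversible opening of ring C in the hot acid stage would add to this.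
- Fallback: run the closure on one arm and join the halves afterwards. Starting from 2 and 7, a Knoevenagel condensation as in step 5 would give the one-armed alkylidene β-keto ester F1. The same thiourea and TsOH sequence would lead, through the one-armed 3-tert-butoxycarbonyl flavanone F2 and its acid F3, to the (S)-3'-bromoflavanone F4. As a small monomer with a single stereocentre, F4 can be brought to enantiopurity by recrystallisation. Base-free reductive homocoupling with zerovalent nickel generated from NiCl2(PPh3)2, Zn and Et4NI in THF at 50 °C would then form the C3'–C3''' bond and return to the route at 11, essentially free of the meso isomer.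

Step 7.
- What may go wrong: enolisation and oxidation may occur at both ketones, which is inherent in the statistics. The silyl enol ether may lose its silyl group before oxidation, or zerovalent palladium formed in the flask may ionise the allylic C2–O1 bond of 12. Each lowers throughput at the most valuable stage.
- Fallback: give up the statistical oxidation and cross-couple the two halves at their final oxidation levels. This sets out from 2 and 7 by way of F1 to F4 of the fallback to step 6. One portion of the bromoflavanone F4 would be dehydrogenated with I2 (cat.) in DMSO at 120 °C to the bromoflavone F5; the harsh conditions are harmless here because no stereocentre survives in this half. Miyaura borylation (B2pin2, Pd(dppf)Cl2, KOAc, dioxane, 90 °C) would give the flavone boronate F6. Suzuki–Miyaura coupling of F6 with a second portion of F4 (Pd(OAc)2, SPhos, anhydrous K3PO4, toluene, 60 °C) would return to the route at 13.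

Step 5.
- What may go wrong: the amine may trigger early oxa-Michael closure of the free phenol onto the new alkylidene, without stereocontrol, or the reaction may stall after one condensation.
- Fallback: keep the phenol masked during the condensation. From 7, silylation (TBSCl, imidazole, DMF) would give the silyl ether F7. Knoevenagel condensation of F7 with 4 under the conditions of step 5 would give the bis-silyl ether F8, which cannot cyclise. Desilylation under mildly acidic conditions (HF·pyridine, THF, 0 °C) frees the phenol without generating a phenoxide and returns to the route at 8.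

Step 4.
- What may go wrong: acylation may occur on oxygen (enol or aryl carbonate) or twice instead of once on carbon, and the product may lactonise onto its ortho phenoxide on warming.
- Fallback: separate O-acylation and C–C bond formation. From 6, deliberate O-acylation (Boc2O, DMAP cat., Et3N, CH2Cl2) would give the aryl tert-butyl carbonate F9. Treatment with LiN(SiMe3)2 (2.2 equiv) in THF at −78 to −20 °C would move the acyl group to the enolate carbon by an intramolecular Baker–Venkataraman rearrangement and return to the route at 7.

Step 8.
- What may go wrong: over-reduction, that is saturation of the C2''=C3'' bond (which would create a second, uncontrolled stereocentre) or hydrogenolysis of the benzylic O1–C2 bond. The reaction may also stall when partly debenzylated material precipitates on the catalyst.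
- Fallback: replace reduction by Lewis-acid dealkylation. From 13, BCl3 with pentamethylbenzene as cation scavenger in CH2Cl2 at −78 °C would cleave all six benzyl ethers without any reducing agent and arrive directly at 14; no new compound is made.

## Further compounds

F1 | step 6 | tert-butyl 2-[2,4-bis(benzyloxy)-6-hydroxybenzoyl]-3-[4-(benzyloxy)-3-bromophenyl]prop-2-enoate, mixture of alkene isomers | CC(C)(C)OC(=O)C(=Cc1ccc(OCc2ccccc2)c(Br)c1)C(=O)c1c(O)cc(OCc2ccccc2)cc1OCc1ccccc1
F2 | step 6 | tert-butyl (2S,3R)-5,7-bis(benzyloxy)-2-[4-(benzyloxy)-3-bromophenyl]-4-oxo-2,3-dihydro-4H-chromene-3-carboxylate | O=C1[C@H](C(=O)OC(C)(C)C)[C@@H](c2ccc(OCc3ccccc3)c(Br)c2)Oc2cc(OCc3ccccc3)cc(OCc3ccccc3)c21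
F3 | step 6 | (2S,3R)-5,7-bis(benzyloxy)-2-[4-(benzyloxy)-3-bromophenyl]-4-oxo-2,3-dihydro-4H-chromene-3-carboxylic acid | O=C1[C@H](C(=O)O)[C@@H](c2ccc(OCc3ccccc3)c(Br)c2)Oc2cc(OCc3ccccc3)cc(OCc3ccccc3)c21
F4 | step 6 | (2S)-5,7-bis(benzyloxy)-2-[4-(benzyloxy)-3-bromophenyl]-2,3-dihydro-4H-chromen-4-one | O=C1C[C@@H](c2ccc(OCc3ccccc3)c(Br)c2)Oc2cc(OCc3ccccc3)cc(OCc3ccccc3)c21
F5 | step 7 | 5,7-bis(benzyloxy)-2-[4-(benzyloxy)-3-bromophenyl]-4H-chromen-4-one | O=c1cc(-c2ccc(OCc3ccccc3)c(Br)c2)oc2cc(OCc3ccccc3)cc(OCc3ccccc3)c12
F6 | step 7 | 5,7-bis(benzyloxy)-2-[4-(benzyloxy)-3-(4,4,5,5-tetramethyl-1,3,2-dioxaborolan-2-yl)phenyl]-4H-chromen-4-one | O=c1cc(-c2ccc(OCc3ccccc3)c(B3OC(C)(C)C(C)(C)O3)c2)oc2cc(OCc3ccccc3)cc(OCc3ccccc3)c12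
F7 | step 5 | tert-butyl 3-[2,4-bis(benzyloxy)-6-(tert-butyldimethylsilyloxy)phenyl]-3-oxopropanoate | CC(C)(C)OC(=O)CC(=O)c1c(O[Si](C)(C)C(C)(C)C)cc(OCc2ccccc2)cc1OCc1ccccc1
F8 | step 5 | di-tert-butyl 3,3'-[6,6'-bis(benzyloxy)biphenyl-3,3'-diyl]bis{2-[2,4-bis(benzyloxy)-6-(tert-butyldimethylsilyloxy)benzoyl]prop-2-enoate}, mixture of alkene isomers | CC(C)(C)OC(=O)C(=Cc1ccc(OCc2ccccc2)c(-c2cc(C=C(C(=O)OC(C)(C)C)C(=O)c3c(O[Si](C)(C)C(C)(C)C)cc(OCc4ccccc4)cc3OCc3ccccc3)ccc2OCc2ccccc2)c1)C(=O)c1c(O[Si](C)(C)C(C)(C)C)cc(OCc2ccccc2)cc1OCc1ccccc1
F9 | step 4 | 2-acetyl-3,5-bis(benzyloxy)phenyl tert-butyl carbonate | CC(=O)c1c(OC(=O)OC(C)(C)C)cc(OCc2ccccc2)cc1OCc1ccccc1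
F0 | step 8 | none | none
A1 | alternative 1 | methyl 4-{6-[6,2'-bis(benzyloxy)-5'-chlorobiphenyl-3-yl]-4-oxo-4H-pyran-2-yl}-3-oxobutanoate | COC(=O)CC(=O)Cc1cc(=O)cc(-c2ccc(OCc3ccccc3)c(-c3cc(Cl)ccc3OCc3ccccc3)c2)o1
A2 | alternative 1 | 2-[6,2'-bis(benzyloxy)-5'-chlorobiphenyl-3-yl]-5,7-dihydroxy-4H-chromen-4-one | O=c1cc(-c2ccc(OCc3ccccc3)c(-c3cc(Cl)ccc3OCc3ccccc3)c2)oc2cc(O)cc(O)c12
A3 | alternative 2 | (2S)-5,7-bis(benzyloxy)-2-[6,6'-bis(benzyloxy)-3'-ethynylbiphenyl-3-yl]-2,3-dihydro-4H-chromen-4-one | O=C1C[C@@H](c2ccc(OCc3ccccc3)c(-c3cc(C#C)ccc3OCc3ccccc3)c2)Oc2cc(OCc3ccccc3)cc(OCc3ccccc3)c21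
A4 | alternative 2 | 2,4,6-tris(benzyloxy)benzonitrile oxide | [O-][N+]#Cc1c(OCc2ccccc2)cc(OCc2ccccc2)cc1OCc1ccccc1
A5 | alternative 2 | (2S)-5,7-bis(benzyloxy)-2-{6,6'-bis(benzyloxy)-3'-[3-(2,4,6-tris(benzyloxy)phenyl)isoxazol-5-yl]biphenyl-3-yl}-2,3-dihydro-4H-chromen-4-one | O=C1C[C@@H](c2ccc(OCc3ccccc3)c(-c3cc(-c4cc(-c5c(OCc6ccccc6)cc(OCc6ccccc6)cc5OCc5ccccc5)no4)ccc3OCc3ccccc3)c2)Oc2cc(OCc3ccccc3)cc(OCc3ccccc3)c21
A6 | alternative 3 | (3S)-3-{6-acetoxy-2'-(benzyloxy)-5'-[5,7-bis(benzyloxy)-4-oxo-4H-chromen-2-yl]biphenyl-3-yl}-3-[3,5-bis(benzyloxy)phenoxy]propanoic acid | OC(=O)C[C@@H](c1ccc(OC(C)=O)c(-c2cc(-c3cc(=O)c4c(OCc5ccccc5)cc(OCc5ccccc5)cc4o3)ccc2OCc2ccccc2)c1)Oc1cc(OCc2ccccc2)cc(OCc2ccccc2)c1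
A7 | alternative 3 | (2S)-2-{6-acetoxy-2'-(benzyloxy)-5'-[5,7-bis(benzyloxy)-4-oxo-4H-chromen-2-yl]biphenyl-3-yl}-5,7-bis(benzyloxy)-2,3-dihydro-4H-chromen-4-one | O=C1C[C@@H](c2ccc(OC(C)=O)c(-c3cc(-c4cc(=O)c5c(OCc6ccccc6)cc(OCc6ccccc6)cc5o4)ccc3OCc3ccccc3)c2)Oc2cc(OCc3ccccc3)cc(OCc3ccccc3)c21
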